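At early times the flask's ratio of other capture product to target is hard to read from the earlier runs: green's first readings are 0 % and 1 %, and the scatter is 1.5 percentage points. I therefore reckon it by hand: if the two nucleophiles capture at an equal pace, the ratio starts at the charge ratio, c(second nucleophile) over c(first nucleophile) as charged, which is 0.611 for this flask.

| flask | substrate | first nucleophile | second nucleophile | remark | time |
|---|---|---|---|---|---|
| teal | 0.10 M | 0.090 M | 0.11 M | run made earlier |  |
| red | 0.10 M | 0.14 M | 0.11 M | run made earlier |  |
| green | 0.050 M | 0.18 M | 0.11 M | run made earlier |  |
| flask | 0.10 M | 0.180 M | 0.110 M |  | 2.0 min |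

- teal (time / s: other capture product / %, target / %): 10.0: 3, 0; 25.0: 7, 4; 40.0: 9, 10; 60.0: 15, 8; 90.0: 20, 8; 120: 21, 10
- red (time / s: other capture product / %, target / %): 20.0: 3, 5; 40.0: 9, 6; 60.0: 11, 9; 80.0: 17, 12; 90.0: 20, 11; 120: 23, 14
- green (time / s: other capture product / %, target / %): 10.0: 0, 1; 30.0: 7, 6; 60.0: 12, 9; 80.0: 18, 11; 120: 22, 15

(each reading ± 1.5 percentage points)

- what was read earlier has a scatter of 1.5 percentage points, one standard deviation
- a reading or a percentage of target counts all its forms, free or not

* ratio of other capture product to target at 4.0 s
* ratio of other capture product to target at 2.0 min
* which of other capture product and target there is more of at 2.0 min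

I turn the settings one after the other. By hand, more first nucleophile lowers the ratio, and it does: with substrate at 0.10 M in both, the last readings fall from 2.10 in teal at 0.090 M to 1.64 in red at 0.14 M, and green, at 0.18 M and 0.050 M of substrate, ends at 1.47. But green's late ratio stands above its charge ratio of 0.611, so I take the charge ratio as a starting value and expect the ratio to climb with time. Substrate does not enter the charge ratio, so I carry green's late value to this flask, which has green's nucleophile charges. By hand, more second nucleophile raises the starting ratio in step with its charge, but teal, red and green were each charged with 0.11 M of it. I commit to 0.611 at 4.0 s and 1.47 at 2.0 min, with other capture product ahead.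

The forecast gives 0.9 early and 1.5 late, with other capture product ahead, and says: “The early ratio is poorly defined by the noise.”

The flask gives 0.601 early, close to the charge ratio of 0.611 and below the forecast, and 1.55 late, with other capture product ahead at 22.1 % against 14.2 % of target.

    substrate → intermediate (k = 0.00657 /s)
    first nucleophile + intermediate → target (k = 23.4 /M/s)
    second nucleophile + intermediate → other capture product (k = 20.9 /M/s)
    intermediate → solvolysis product (k = 1.65 /s)
    2 first nucleophile → homo dimer (k = 0.141 /M/s)
    second nucleophile + target ⇌ idle adduct, settled at all times (K = 4.00 /M)

The selectivity factor, the ratio of the two capture constants, is 0.893, not the equal pace I assumed. In this flask, the substrate fell to 45.5 % of what was charged by 2.00 min and fed the intermediate, while the homo dimer step ran alongside and first nucleophile stood at 60.9 % of its charge after 0.200 min and 12.2 % after 2.00 min. Second nucleophile was still at 76.7 % of its charge at that end, and the two products had stood level at 8.44 % each after 0.675 min. In a neighbour flask with 0.28 M of second nucleophile, the charge ratio is 1.56 and the early ratio is 1.53.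

Readings and results are simulated from invented constants, and the scatter is random.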